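**Plan**

- Feature: in ring C of the flavonol, the C3 hydroxyl and the C4 carbonyl are the enol tautomer of a 2-arylchromane-3,4-dione, which is the oxidised form of an acyloin across C3–C4. A carbene-catalysed benzoin closure between two aldehyde carbons can therefore build ring C.
- Cuts: C3–C4 (acyloin), then the O1–C2 ether bond (phenoxide alkylation), the aryl–C2 bond of ring B (aryllithium plus glyoxylate), the O–CMe2 bond of the dimethylpyran ring, and the two C-prenyl bonds of ring A.
- Forward: ring A is C-prenylated twice and protected; the dimethylpyran ring is closed on the future ring B; the two halves are joined through the ether oxygen; ring C closes last and is then oxidised and deprotected.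
- Stereochemistry: the target has no stereocentre. C2 and C3 of the intermediates are racemic, need no control, and are erased when ring C becomes aromatic.

Key step: step 9

Assumption: the acyloin of step 9 is written as the trans 3-hydroxy-4-ketone (racemic, one enantiomer drawn); a cis isomer or the regioisomeric 4-hydroxy-3-ketone would converge on the same dione in step 10.

**Route**

Step 1
Reactants: 1 2,4,6-trihydroxybenzaldehyde; 2 prenyl bromide (1-bromo-3-methylbut-2-ene, 2.2 equiv)
Product: 3 2,4,6-trihydroxy-3,5-bis(3-methylbut-2-en-1-yl)benzaldehyde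
Conditions: KOH (10% aq), 0 °C to rt
Reagents that add atoms: none
Why: C-alkylation of the ambident phloroglucinol-type phenoxide in water (phenoxide C-prenylation): the two ring carbons that still carry hydrogen lie between hydroxyl groups and each should take one prenyl group, while the formyl group and the limit of two equivalents of bromide hold back a third, dearomatising alkylation.

Step 2
Reactants: 3 2,4,6-trihydroxy-3,5-bis(3-methylbut-2-en-1-yl)benzaldehyde
Product: 4 2-hydroxy-4,6-bis(methoxymethoxy)-3,5-bis(3-methylbut-2-en-1-yl)benzaldehyde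
Conditions: MOMCl (2.2 equiv), iPr2NEt, CH2Cl2, 0 °C
Reagents that add atoms: chloromethyl methyl ether (MOMCl), COCCl
Why: Base-mediated O-alkylation with the chloromethyl ether (acetal-type protection): the para hydroxyl and one of the two equivalent ortho hydroxyls react, and the last hydroxyl stays free because its hydrogen bond to the formyl oxygen makes it the least nucleophilic, so a single bis-ether should result.

Step 3
Reactants: 5 4-bromo-2-hydroxybenzaldehyde; 6 2-methylprop-1-en-1-ylmagnesium bromide (2.5 equiv)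
Product: 9 7-bromo-2,2-dimethyl-2H-chromene, via allylic diol 7 (not isolated), via ortho-quinone methide 8 (not isolated)
Conditions: THF, 0 °C to rt; H2O quench; crude 7, pyridinium p-toluenesulfonate (cat.), toluene, 80 °C
Reagents that add atoms: none
Why: Grignard 1,2-addition (the first equivalent is consumed by the phenol) gives a carbinol that is benzylic and allylic, which mild acid dehydrates to the ortho-quinone methide that closes by oxa-6π electrocyclisation; since the oxygen and the side chain are already ortho on the ring, bromine can only end up at C7.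

Step 4
Reactants: 9 7-bromo-2,2-dimethyl-2H-chromene; 10 ethyl glyoxylate
Product: 12 ethyl 2-(2,2-dimethyl-2H-chromen-7-yl)-2-hydroxyacetate (racemic), via chromen-7-yllithium 11 (not isolated)
Conditions: n-BuLi, THF, −78 °C; then 10 (freshly distilled), −78 °C; H2O quench
Reagents that add atoms: none
Why: Bromine–lithium exchange at −78 °C followed by 1,2-addition of the aryllithium to the aldehyde of ethyl glyoxylate, which is far more electrophilic than its ester group, should give the racemic mandelate.

Step 5
Reactants: 12 ethyl 2-(2,2-dimethyl-2H-chromen-7-yl)-2-hydroxyacetate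
Product: 13 ethyl 2-(2,2-dimethyl-2H-chromen-7-yl)-2-(methanesulfonyloxy)acetate (racemic)
Conditions: MsCl, Et3N, CH2Cl2, 0 °C
Reagents that add atoms: methanesulfonyl chloride (MsCl), CS(=O)(=O)Cl
Why: Mesylation of a secondary alcohol; the adjacent ester disfavours ionisation, so the benzylic sulfonate should be stable enough to isolate and should react later by direct displacement.

Step 6
Reactants: 4 2-hydroxy-4,6-bis(methoxymethoxy)-3,5-bis(3-methylbut-2-en-1-yl)benzaldehyde; 13 ethyl 2-(2,2-dimethyl-2H-chromen-7-yl)-2-(methanesulfonyloxy)acetate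
Product: 14 ethyl 2-(2,2-dimethyl-2H-chromen-7-yl)-2-[6-formyl-3,5-bis(methoxymethoxy)-2,4-bis(3-methylbut-2-en-1-yl)phenoxy]acetate (racemic)
Conditions: Cs2CO3, DMF, 0 °C to rt
Reagents that add atoms: none
Why: Williamson ether synthesis by SN2 displacement at a benzylic carbon that is also α to an ester, an electrophile reactive enough for the hindered, hydrogen-bonded phenol once it is its cesium phenoxide; at room temperature the 2-formylphenoxy ester should persist without aldol closure to a benzofuran.

Step 7
Reactants: 14 ethyl 2-(2,2-dimethyl-2H-chromen-7-yl)-2-[6-formyl-3,5-bis(methoxymethoxy)-2,4-bis(3-methylbut-2-en-1-yl)phenoxy]acetate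
Product: 15 2-(2,2-dimethyl-2H-chromen-7-yl)-2-[6-(hydroxymethyl)-3,5-bis(methoxymethoxy)-2,4-bis(3-methylbut-2-en-1-yl)phenoxy]ethan-1-ol (racemic)
Conditions: LiAlH4, THF, 0 °C; H2O quench; crude taken on
Reagents that add atoms: none
Why: LiAlH4 reduces the ester and the aryl aldehyde to primary alcohols in one operation and leaves acetals, aryl ethers and alkenes alone, so the two carbonyl groups need not be told apart; the electron-rich benzylic alcohol is kept away from acid and silica.

Step 8
Reactants: 15 2-(2,2-dimethyl-2H-chromen-7-yl)-2-[6-(hydroxymethyl)-3,5-bis(methoxymethoxy)-2,4-bis(3-methylbut-2-en-1-yl)phenoxy]ethan-1-ol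
Product: 16 2-(2,2-dimethyl-2H-chromen-7-yl)-2-[6-formyl-3,5-bis(methoxymethoxy)-2,4-bis(3-methylbut-2-en-1-yl)phenoxy]acetaldehyde (racemic)
Conditions: Dess–Martin periodinane (2.5 equiv), NaHCO3, CH2Cl2, 0 °C to rt; crude 16 used at once
Reagents that add atoms: none
Why: Dess–Martin oxidation converts both primary alcohols into aldehydes without over-oxidation, and the bicarbonate buffer keeps the medium neutral so that neither the acid-labile benzylic alcohol ionises nor the enolisable α-aryloxy aldehyde undergoes aldol addition before the next step.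

Step 9
Reactants: 16 2-(2,2-dimethyl-2H-chromen-7-yl)-2-[6-formyl-3,5-bis(methoxymethoxy)-2,4-bis(3-methylbut-2-en-1-yl)phenoxy]acetaldehyde
Product: 17 (2R*,3R*)-2-(2,2-dimethyl-2H-chromen-7-yl)-3-hydroxy-5,7-bis(methoxymethoxy)-6,8-bis(3-methylbut-2-en-1-yl)-2,3-dihydro-4H-chromen-4-one (trans, racemic)
Conditions: 2-(pentafluorophenyl)-6,7-dihydro-5H-pyrrolo[2,1-c][1,2,4]triazol-2-ium tetrafluoroborate (15 mol %), iPr2NEt (15 mol %), toluene, rt, argon
Reagents that add atoms: none
Why: Proposed new method: the triazolylidene freed by the weak base adds to an aldehyde carbon, proton transfer gives the Breslow intermediate (an acyl anion equivalent), this enaminol adds to the second aldehyde and the carbene leaves from the resulting alkoxide, the closest known reaction type being the triazolium-catalysed crossed benzoin cyclisation of salicylaldehyde-derived keto aldehydes to 3-hydroxychroman-4-ones together with the acyloin cyclisation of 1,6-dialdehydes. Ring C closes 6-exo-trig at the acceptor carbonyl through formation of the C3–C4 bond. The new C3 stereocentre should be placed trans to the C2 aryl group by a chair-like transition state with that aryl group equatorial, and because C2 before closure and C3 after closure can epimerise through enols the trans acyloin should also be the thermodynamic product; both centres vanish in step 10, so this control is not essential. The step needs acyloin closure to win over aldol closure of the enolisable aldehyde onto the aryl aldehyde (a five-membered ring) and over loss of the aryloxide from a Breslow intermediate formed at the aliphatic aldehyde. The first is secured by the barely basic catalyst system and by the reversibility of an aldol that cannot dehydrate at its quaternary carbon; the second is only favoured, not guaranteed, by the two ortho oxygen substituents that assist carbene addition at the aryl aldehyde, by the α-branching that slows Breslow formation at the aliphatic aldehyde and by a non-polar solvent that disfavours ion-pair formation. Which aldehyde ends up as the ketone does not matter, since both acyloins give the same 3,4-dione on oxidation.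

Step 10
Reactants: 17 (2R*,3R*)-2-(2,2-dimethyl-2H-chromen-7-yl)-3-hydroxy-5,7-bis(methoxymethoxy)-6,8-bis(3-methylbut-2-en-1-yl)-2,3-dihydro-4H-chromen-4-one
Product: 19 2-(2,2-dimethyl-2H-chromen-7-yl)-3-hydroxy-5,7-bis(methoxymethoxy)-6,8-bis(3-methylbut-2-en-1-yl)-4H-chromen-4-one, via chromane-3,4-dione 18 (not isolated)
Conditions: Dess–Martin periodinane (1.3 equiv), NaHCO3, CH2Cl2, 0 °C to rt
Reagents that add atoms: none
Why: Dess–Martin oxidation of the secondary acyloin gives the 3,4-dione, whose C2 hydrogen (benzylic, α to the ring oxygen and to the new ketone) is acidic enough for spontaneous enolisation to the aromatic 3-hydroxypyran-4-one, which removes both stereocentres.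

Step 11
Reactants: 19 2-(2,2-dimethyl-2H-chromen-7-yl)-3-hydroxy-5,7-bis(methoxymethoxy)-6,8-bis(3-methylbut-2-en-1-yl)-4H-chromen-4-one
Product: 20 2-(2,2-dimethyl-2H-chromen-7-yl)-3,5,7-trihydroxy-6,8-bis(3-methylbut-2-en-1-yl)-4H-chromen-4-one
Conditions: 3 M aq HCl, MeOH–THF, 45 °C
Reagents that add atoms: none
Why: Acid-catalysed hydrolysis of the two methoxymethyl acetals; dilute acid at moderate temperature should spare the prenyl groups from cyclisation onto the freed phenols and leave the chromene double bond untouched.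

**Compound list**

1 | 2,4,6-trihydroxybenzaldehyde | O=Cc1c(O)cc(O)cc1O | starting material
2 | prenyl bromide (1-bromo-3-methylbut-2-ene) | CC(C)=CCBr | starting material
3 | 2,4,6-trihydroxy-3,5-bis(3-methylbut-2-en-1-yl)benzaldehyde | O=Cc1c(O)c(CC=C(C)C)c(O)c(CC=C(C)C)c1O | intermediate
4 | 2-hydroxy-4,6-bis(methoxymethoxy)-3,5-bis(3-methylbut-2-en-1-yl)benzaldehyde | O=Cc1c(O)c(CC=C(C)C)c(OCOC)c(CC=C(C)C)c1OCOC | intermediate
5 | 4-bromo-2-hydroxybenzaldehyde | O=Cc1ccc(Br)cc1O | starting material
6 | 2-methylprop-1-en-1-ylmagnesium bromide (THF solution) | CC(C)=C[Mg]Br | starting material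
7 | 5-bromo-2-(1-hydroxy-3-methylbut-2-en-1-yl)phenol (racemic, not isolated) | CC(C)=CC(O)c1ccc(Br)cc1O | intermediate
8 | (6Z)-3-bromo-6-(3-methylbut-2-en-1-ylidene)cyclohexa-2,4-dien-1-one (not isolated) | CC(C)=C\C=C1/C(=O)C=C(Br)C=C1 | intermediate
9 | 7-bromo-2,2-dimethyl-2H-chromene | CC1(C)C=Cc2ccc(Br)cc2O1 | intermediate
10 | ethyl glyoxylate | CCOC(=O)C=O | starting material
11 | (2,2-dimethyl-2H-chromen-7-yl)lithium (not isolated) | [Li]c1ccc2C=CC(C)(C)Oc2c1 | intermediate
12 | ethyl 2-(2,2-dimethyl-2H-chromen-7-yl)-2-hydroxyacetate (racemic) | CCOC(=O)C(O)c1ccc2C=CC(C)(C)Oc2c1 | intermediate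
13 | ethyl 2-(2,2-dimethyl-2H-chromen-7-yl)-2-(methanesulfonyloxy)acetate (racemic) | CCOC(=O)C(OS(C)(=O)=O)c1ccc2C=CC(C)(C)Oc2c1 | intermediate
14 | ethyl 2-(2,2-dimethyl-2H-chromen-7-yl)-2-[6-formyl-3,5-bis(methoxymethoxy)-2,4-bis(3-methylbut-2-en-1-yl)phenoxy]acetate (racemic) | CCOC(=O)C(Oc1c(CC=C(C)C)c(OCOC)c(CC=C(C)C)c(OCOC)c1C=O)c1ccc2C=CC(C)(C)Oc2c1 | intermediate
15 | 2-(2,2-dimethyl-2H-chromen-7-yl)-2-[6-(hydroxymethyl)-3,5-bis(methoxymethoxy)-2,4-bis(3-methylbut-2-en-1-yl)phenoxy]ethan-1-ol (racemic) | OCC(Oc1c(CC=C(C)C)c(OCOC)c(CC=C(C)C)c(OCOC)c1CO)c1ccc2C=CC(C)(C)Oc2c1 | intermediate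
16 | 2-(2,2-dimethyl-2H-chromen-7-yl)-2-[6-formyl-3,5-bis(methoxymethoxy)-2,4-bis(3-methylbut-2-en-1-yl)phenoxy]acetaldehyde (racemic) | O=CC(Oc1c(CC=C(C)C)c(OCOC)c(CC=C(C)C)c(OCOC)c1C=O)c1ccc2C=CC(C)(C)Oc2c1 | intermediate
17 | (2R*,3R*)-2-(2,2-dimethyl-2H-chromen-7-yl)-3-hydroxy-5,7-bis(methoxymethoxy)-6,8-bis(3-methylbut-2-en-1-yl)-2,3-dihydro-4H-chromen-4-one (trans, racemic, one enantiomer drawn) | CC1(C)C=Cc2ccc(cc2O1)[C@@H]1[C@@H](O)C(=O)c2c(OCOC)c(CC=C(C)C)c(OCOC)c(CC=C(C)C)c2O1 | intermediate
18 | 2-(2,2-dimethyl-2H-chromen-7-yl)-5,7-bis(methoxymethoxy)-6,8-bis(3-methylbut-2-en-1-yl)chromane-3,4-dione (racemic, not isolated) | CC1(C)C=Cc2ccc(cc2O1)C1Oc2c(CC=C(C)C)c(OCOC)c(CC=C(C)C)c(OCOC)c2C(=O)C1=O | intermediate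
19 | 2-(2,2-dimethyl-2H-chromen-7-yl)-3-hydroxy-5,7-bis(methoxymethoxy)-6,8-bis(3-methylbut-2-en-1-yl)-4H-chromen-4-one | CC1(C)C=Cc2ccc(cc2O1)-c1oc2c(CC=C(C)C)c(OCOC)c(CC=C(C)C)c(OCOC)c2c(=O)c1O | intermediate
20 | 2-(2,2-dimethyl-2H-chromen-7-yl)-3,5,7-trihydroxy-6,8-bis(3-methylbut-2-en-1-yl)-4H-chromen-4-one | CC(C)=CCc1c(O)c(CC=C(C)C)c2oc(-c3ccc4c(c3)OC(C)(C)C=C4)c(O)c(=O)c2c1O | target

**Step count and risks**

Total: 11 steps. Longest linear sequence: 9 steps (steps 3, 4, 5, 6, 7, 8, 9, 10, 11, from 5 to 20).

Steps most likely to fail: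

1. Step 9 (proposed new method). The carbene may engage the aliphatic aldehyde, and its Breslow intermediate may expel the aryloxide (internal redox to an aryl ester) faster than it closes the ring; base-induced aldol closure to the five-membered ring may also intervene. The fallback is chalcone chemistry, which is known; it sets out from 4 and 9 and comes back at 19. MeMgBr (excess, THF, 0 °C) should add to the formyl group of 4 to give 1-[2-hydroxy-4,6-bis(methoxymethoxy)-3,5-bis(3-methylbut-2-en-1-yl)phenyl]ethan-1-ol F1, which MnO2 (CH2Cl2, rt) should oxidise to 1-[2-hydroxy-4,6-bis(methoxymethoxy)-3,5-bis(3-methylbut-2-en-1-yl)phenyl]ethan-1-one F2. Bromide 9 would be formylated (n-BuLi, THF, −78 °C; then DMF) to 2,2-dimethyl-2H-chromene-7-carbaldehyde F3. Claisen–Schmidt condensation of F2 with F3 (KOH, EtOH, rt) should give (2E)-3-(2,2-dimethyl-2H-chromen-7-yl)-1-[2-hydroxy-4,6-bis(methoxymethoxy)-3,5-bis(3-methylbut-2-en-1-yl)phenyl]prop-2-en-1-one F4. Algar–Flynn–Oyamada oxidation (H2O2, NaOH, MeOH, 0 °C to rt) closes ring C to flavonol 19, and the route continues with step 11.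

2. Step 8. The electron-rich benzylic alcohol of 15 may ionise, and the dialdehyde may undergo aldol self-reaction during oxidation and handling. The fallback never reduces the aryl aldehyde; it sets out from 14 and comes back at 16. Saponification (LiOH, THF–H2O, 0 °C) should give 2-(2,2-dimethyl-2H-chromen-7-yl)-2-[6-formyl-3,5-bis(methoxymethoxy)-2,4-bis(3-methylbut-2-en-1-yl)phenoxy]acetic acid F5. Coupling with EtSH (EDC, 4-(dimethylamino)pyridine, CH2Cl2) should give S-ethyl 2-(2,2-dimethyl-2H-chromen-7-yl)-2-[6-formyl-3,5-bis(methoxymethoxy)-2,4-bis(3-methylbut-2-en-1-yl)phenoxy]ethanethioate F6. Fukuyama reduction (Et3SiH, Pd/C, acetone, rt) should take the thioester alone to the aldehyde, giving 16.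

3. Step 1. The degree and site of alkylation may be poorly controlled (mono- and tri-alkylation, O-alkylation, geminal dialkylation with loss of aromaticity). The fallback sets out from 1 and comes back at 3: Friedel–Crafts prenylation with 2-methylbut-3-en-2-ol and BF3·OEt2 in dioxane at rt, in which the prenyl cation attacks the two free ring carbons under acidic conditions where O-alkylation and dearomatisation do not compete. No compound outside the list is needed (F0).

**Further compounds**

F1 | step 9 | 1-[2-hydroxy-4,6-bis(methoxymethoxy)-3,5-bis(3-methylbut-2-en-1-yl)phenyl]ethan-1-ol (racemic) | CC(O)c1c(O)c(CC=C(C)C)c(OCOC)c(CC=C(C)C)c1OCOC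
F2 | step 9 | 1-[2-hydroxy-4,6-bis(methoxymethoxy)-3,5-bis(3-methylbut-2-en-1-yl)phenyl]ethan-1-one | CC(=O)c1c(O)c(CC=C(C)C)c(OCOC)c(CC=C(C)C)c1OCOC
F3 | step 9 | 2,2-dimethyl-2H-chromene-7-carbaldehyde | O=Cc1ccc2C=CC(C)(C)Oc2c1
F4 | step 9 | (2E)-3-(2,2-dimethyl-2H-chromen-7-yl)-1-[2-hydroxy-4,6-bis(methoxymethoxy)-3,5-bis(3-methylbut-2-en-1-yl)phenyl]prop-2-en-1-one | O=C(/C=C/c1ccc2C=CC(C)(C)Oc2c1)c1c(O)c(CC=C(C)C)c(OCOC)c(CC=C(C)C)c1OCOC
F5 | step 8 | 2-(2,2-dimethyl-2H-chromen-7-yl)-2-[6-formyl-3,5-bis(methoxymethoxy)-2,4-bis(3-methylbut-2-en-1-yl)phenoxy]acetic acid (racemic) | OC(=O)C(Oc1c(CC=C(C)C)c(OCOC)c(CC=C(C)C)c(OCOC)c1C=O)c1ccc2C=CC(C)(C)Oc2c1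
F6 | step 8 | S-ethyl 2-(2,2-dimethyl-2H-chromen-7-yl)-2-[6-formyl-3,5-bis(methoxymethoxy)-2,4-bis(3-methylbut-2-en-1-yl)phenoxy]ethanethioate (racemic) | CCSC(=O)C(Oc1c(CC=C(C)C)c(OCOC)c(CC=C(C)C)c(OCOC)c1C=O)c1ccc2C=CC(C)(C)Oc2c1
F0 | step 1 | none | none
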